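## Retrosynthetic overview
1. The quinone comes from 3-nonadecylphenol by oxygenation at the free para carbon, mirroring the natural sequence phenol → quinol → quinone.
2. The phenol comes from 6-nonadecylsalicylic acid (anacardic acid 19:0) by loss of CO2.
3. The only ring is closed by a C2→C7 aldol condensation and dehydration of the partly reduced linear tetraketide 3,7-dioxohexacos-5-enoic acid.
4. The tetraketide is made in the flask by decarboxylative C4–C5 coupling of acetonedicarboxylic acid (two condensed malonyl units) with a C22 β-chlorovinyl ketone.
5. The β-chlorovinyl ketone comes from icosanoic acid (the C20 starter unit) and acetylene.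

Assumption: the SMILES has no stereocentre and no stereogenic double bond, so the target is the achiral compound 2-nonadecyl-1,4-benzoquinone (C25H42O2) and no enantiomer has to be set.

## Route

Step 1
Reactants: 1 icosanoic acid (arachidic acid); 2 acetylene
Product: 4 (E)-1-chlorodocos-1-en-3-one, via icosanoyl chloride 3 (not isolated)
Conditions: SOCl2 (1.5 equiv), DMF (cat.), 60 °C, then evaporate; HC≡CH (bubbled), AlCl3 (1.2 equiv), CH2Cl2, 0 °C → rt; ice/aq. HCl
Reagents that add atoms: thionyl chloride ClS(Cl)=O; aluminium chloride Cl[Al](Cl)Cl (the vinylic Cl is delivered from AlCl4−, which pools the chlorides of both)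
Why: Acid chloride formation is followed by a Friedel–Crafts-type (Kondakov) acylation of acetylene, the classical route from aliphatic acid chlorides to β-chlorovinyl ketones, in which the acylium ion adds to the alkyne and chloride from AlCl4− caps the vinyl cation; the E/Z ratio does not matter because step 2 erases the geometry.

Step 2
Reactants: 4 (E)-1-chlorodocos-1-en-3-one; 5 3-oxopentanedioic acid (acetonedicarboxylic acid)
Product: 9 3-nonadecylphenol, via ketovinylated 3-oxoglutaric acid 6 (not isolated), via (E)-3,7-dioxohexacos-5-enoic acid 7 (not isolated), via 6-nonadecylsalicylic acid 8 (not isolated)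
Conditions: 5 (2 equiv), Et3N (5 equiv), DABCO (20 mol %), THF–MeCN, slow addition of 4, 0 °C → rt; AcOH to pH ≈ 6, piperidine (20 mol %), 45 °C; aq. HCl work-up, crude melt, 190 °C, N2, 1 h (nothing purified before 9)
Reagents that add atoms: none
Why: Proposed new method: this is a di-decarboxylative [3+3] benzannulation in which the enol of 5 attacks the amine-activated β-acylvinyl electrophile (ketovinylation by addition–elimination) to give 6, the C4 carboxyl of 6 leaves readily because it releases a glutaconaldehyde-type dienolate, the resulting ene-dione 7 equilibrates E/Z through that dienolate and closes by intramolecular Knoevenagel–aldol attack of its β-keto-acid methylene C2 on the C7 ketone, loss of water aromatises the ring to 8, and heat removes the last CO2 as it does for anacardic acids; the closest known reaction types are the ketovinylation/cyclisation of acetoacetates with β-chlorovinyl ketones to salicylates, the Robinson–Schöpf and amine-catalysed didecarboxylative Michael/aldol annulations of acetonedicarboxylic acid with enals, and the base-induced ring closure of pyrylium pseudobases to phenols; the nucleophile is symmetric, so either order of bond formation gives the same phenol, and no stereocentre remains in the product.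

Step 3
Reactants: 9 3-nonadecylphenol
Product: 10 2-nonadecylcyclohexa-2,5-diene-1,4-dione (2-nonadecyl-1,4-benzoquinone)
Conditions: (KSO3)2NO (2.5 equiv), KH2PO4 buffer, Bu4NHSO4 (10 mol %), CH2Cl2–H2O, rt
Reagents that add atoms: potassium nitrosodisulfonate (Fremy's salt) [K+].[K+].[O]N(S(=O)(=O)[O-])S(=O)(=O)[O-]
Why: In this Teuber oxidation one nitroxyl radical abstracts the phenolic hydrogen, a second couples through its oxygen at the unsubstituted para carbon, and loss of imidodisulfonate gives the p-quinone, as known for m-cresol → toluquinone; the saturated chain is inert and no stereocentre is formed.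

## Compound list
1 | icosanoic acid (arachidic acid) | CCCCCCCCCCCCCCCCCCCC(=O)O | starting material
2 | acetylene | C#C | starting material
3 | icosanoyl chloride | CCCCCCCCCCCCCCCCCCCC(=O)Cl | intermediate
4 | (E)-1-chlorodocos-1-en-3-one | CCCCCCCCCCCCCCCCCCCC(=O)/C=C/Cl | intermediate
5 | 3-oxopentanedioic acid (acetonedicarboxylic acid) | OC(=O)CC(=O)CC(=O)O | starting material
6 | 2-[(E)-3-oxodocos-1-enyl]-3-oxopentanedioic acid (racemic, configurationally labile CH) | CCCCCCCCCCCCCCCCCCCC(=O)/C=C/C(C(=O)O)C(=O)CC(=O)O | intermediate
7 | (E)-3,7-dioxohexacos-5-enoic acid (linear, partly reduced tetraketide) | CCCCCCCCCCCCCCCCCCCC(=O)/C=C/CC(=O)CC(=O)O | intermediate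
8 | 2-hydroxy-6-nonadecylbenzoic acid (6-nonadecylsalicylic acid) | CCCCCCCCCCCCCCCCCCCc1cccc(O)c1C(=O)O | intermediate
9 | 3-nonadecylphenol | CCCCCCCCCCCCCCCCCCCc1cccc(O)c1 | intermediate
10 | 2-nonadecylcyclohexa-2,5-diene-1,4-dione | CCCCCCCCCCCCCCCCCCCC1=CC(=O)C=CC1=O | target

## Step count and risks
Total step count: 3. Longest linear sequence: 3.

**Most likely to fail: step 2.**
- Risks:
  - 5 or 7 may lose all its CO2 before the ring closes. The chain-side CH2 (C8) could then compete in the aldol and give 3-methyl-2-octadecylphenol.
  - 4 may trimerise to a triacylbenzene under amine.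
  - 5 may be ketovinylated twice.
- Fallback: it sets out from 4 and comes back at 8.
  - Treat 4 with NaOMe in MeOH to give 1,1-dimethoxydocosan-3-one F3.
  - Combine this with commercial 1-methoxy-1,3-bis(trimethylsilyloxy)buta-1,3-diene and TiCl4 in CH2Cl2 (−78 °C → rt). In this Lewis-acid [3+3] cyclocondensation the diene terminus takes the acetal carbon and C2 then closes on the ketone, giving methyl 2-hydroxy-6-nonadecylbenzoate F4.
  - Cleave the hindered ester with KOH in DMSO–H2O at 100 °C to give 8, which is melted at 190 °C to 9 as in the route.

**Second: step 1.**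
- Risks: the waxy acid chloride may take up acetylene sluggishly, and tar may form with AlCl3.
- Fallback: it sets out from 3 and comes back at 6. It replaces electrophilic acylation of the alkyne with nucleophilic acetylide addition.
  - React 3 with MeNH(OMe)·HCl and Et3N in CH2Cl2 to give N-methoxy-N-methylicosanamide F1.
  - Add ethynylmagnesium bromide in THF at 0 °C to give docos-1-yn-3-one F2.
  - F2 takes the place of 4 under the step 2 conditions. Conjugate addition of 5 to the ynone gives 6 directly, and the cascade runs on to 9.

**Third: step 3.**
- Risks: the C19 phenol may transfer poorly to the aqueous radical, and phenoxyl radicals may couple.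
- Fallback: it sets out from 9 and comes back at 10. It uses two-electron iodine(III) dearomatisation instead of radical oxidation.
  - Treat 9 with PhI(OAc)2 (2.2 equiv) in MeOH–CH2Cl2 to give the quinone monoketal 4,4-dimethoxy-3-nonadecylcyclohexa-2,5-dien-1-one F5.
  - Hydrolyse it with 1 M HCl in THF to give 10.

## Further compounds
F1 | step 1 | N-methoxy-N-methylicosanamide | CCCCCCCCCCCCCCCCCCCC(=O)N(C)OC
F2 | step 1 | docos-1-yn-3-one | CCCCCCCCCCCCCCCCCCCC(=O)C#C
F3 | step 2 | 1,1-dimethoxydocosan-3-one | CCCCCCCCCCCCCCCCCCCC(=O)CC(OC)OC
F4 | step 2 | methyl 2-hydroxy-6-nonadecylbenzoate | CCCCCCCCCCCCCCCCCCCc1cccc(O)c1C(=O)OC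
F5 | step 3 | 4,4-dimethoxy-3-nonadecylcyclohexa-2,5-dien-1-one | CCCCCCCCCCCCCCCCCCCC1=CC(=O)C=CC1(OC)OC
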